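Remark on the chemistry: two senses of selectivity cannot be fixed on paper, and the first is assumed. The lipase of step 1 is taken to acylate (R)-lavandulol faster (if not, the ester fraction is saponified to 2), and the phosphoric acid of step 14 is used as the enantiomer that favours the (2R,3S) adduct.

## Structural features

The target 28 is a 2,3-trans-dihydroflavonol: a chroman-4-one (ring A fused to ring C) with a 2,4-dihydroxyphenyl ring B on C2 and a hydroxyl on C3. Ring A is a fully substituted phloroglucinol in which O1, O5 and O7 alternate with three carbon substituents: the C4 carbonyl carbon on C4a, a 3-hydroxy-3-methylbutyl chain on C6 and a lavandulyl group on C8. C2 (R) and C3 (R) are adjacent stereocentres; the third, (R) in the lavandulyl chain, lies two carbons outside ring A and is too remote to steer anything in ring C. The α-ketol/β-aryloxy ketone is base-sensitive (ring opening to the chalcone, epimerisation, dehydrogenation to the flavonol). The isopropenyl and trisubstituted alkenes and the tertiary alcohol each sit next to a phenol and can cyclise to chromans under acid. The real difficulty is twofold: a hexasubstituted benzene whose three oxygens must be told apart, and absolute control of C2/C3 without help from the remote centre. The key step reads O1–C8a–C4a–C4 as an ortho-quinone methide of ring A and C2–C3 as the double bond of an (E)-arylvinyl ester of ring B, so that ring C forms in one [4+2] event with O3 already in place. The adduct is a flavan-3-yl ester with C4 as CH2, which is two oxidation stages (four electrons) below the target ketone and not one, so two oxidations are planned after the cycloaddition. The (S)-alcohol 2 maps onto the (R) descriptor of the aryl-bound lavandulyl group only through a change of CIP priorities.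

## Logic of the disconnections

28 ⇐ 27 ⇐ 25. Cut: two O–Si bonds (O3, side-chain O), then four aryl O–CH2OMe bonds. Reason: every heteroatom stays masked until the skeleton and oxidation level are complete. Gain: 25 has no free phenol, so it tolerates oxidants. Demand: the acetals must come off without protic mineral acid (alkenes, tertiary alcohol) and the silyl groups without base (α-ketol). Methoxymethyl was preferred to silyl on the phenols because aryl silyl ethers ortho/para to a formyl group would not survive the aqueous base and fluoride used to build 11 and 18.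

25 ⇐ 24 ⇐ 23. Cut: the two C4–O bonds of the carbonyl, back to C4–H2. Reason: this connects the target to the flavan produced by the cycloaddition. Gain: the ketone and its base sensitivity are absent during ring construction. Demand: hydride abstraction must occur at C4 (stabilised by ring A) and not at C2 (stabilised by ring B and O1), and the second oxidation must not epimerise C3.

23 ⇐ 22 ⇐ 21. Cut: O3–Si, replaced by O3–acyl. Reason: the ester is needed as the enol derivative in the cycloaddition, but at C3 it would participate in the C4 cation and could later be removed from an α-ketol only with base. Gain: a non-participating ether for the oxidations. Demand: ester cleavage without base.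

21 ⇐ 14 + 19 (through 20). Cut: C3–C4 and O1–C2. Reason: both bonds, ring C and both stereocentres arise in one convergent union of a ring A piece and a ring B piece of similar size. Gain: two achiral (at the reacting sites) fragments replace a stereodefined heterocycle. Demand: 19 must be geometrically pure (E), since its geometry encodes the trans relationship; only O8a may be free in 14 so that one quinone methide forms; the catalyst must choose the alkene face.

14 ⇐ 13 ⇐ 11 + 3 (through 12). Cut: the benzylic C4–O level back to the aldehyde, then the C8–CH2 bond. Reason: 14 is too labile to carry, so it is made last from a stable aldehyde; the lavandulyl unit enters late as an sp3 organometallic. Gain: the chiral side chain is a separate building block. Demand: a coupling at a di-ortho-substituted bromide that outruns β-hydride elimination and tolerates a phenol and an aldehyde.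

11 ⇐ 7 + 9 (through 10); 7 ⇐ 6 ⇐ 5 ⇐ 4. Cut: the C6–CH2 bond, then C–I, C–Br and two O–CH2OMe bonds. Reason: 4 already holds the C4 carbon, and its chelated ortho-hydroxyl singles out O8a in one protection step. The two ring positions left are then addressed by halogens of different reactivity. Gain: ring A is reduced to a commercial aldehyde. Demand: the first halogen must go ortho to the free hydroxyl, and C–I must couple before C–Br.

3 ⇐ 2 ⇐ 1 and 9 ⇐ 8. Cut: C–I back to C–OH, then resolution of the racemate; O–Si back to the tertiary alcohol. Reason: both side chains come from cheap commercial alcohols. Demand: a kinetic resolution that can be pushed to high enantiopurity of the slower-reacting alcohol.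

19 ⇐ 18 ⇐ 17 ⇐ 16 ⇐ 15. Cut: the vinyl C–O bond of the enol ester, then the C=C bond, then two O–CH2OMe bonds. Reason: a stereoretentive C–O coupling on an (E)-alkenylboron compound fixes the geometry, which enolate O-acylation of the arylacetaldehyde would not. Demand: an (E)-selective olefination and retention in the copper step.

## Other disconnections considered

Alternative 1: The cut removes ring A itself (C6–C7, C7–C8, C4a–C8a). Forward, heating cyclobutenone A2 with siloxyalkyne A3 would start a cascade (4π opening to a vinylketene, [2+2] with the alkyne, second 4π opening, 6π closure, tautomerisation) giving phenol A1 with O7 free, O8a silylated and O5 ethylated. In its favour: the positions of all substituents follow from the mechanism, the three oxygens are differentiated at birth, and no cross-coupling on a crowded arene is needed. On regiochemical certainty of ring A it is better than the chosen plan, which relies on the order of two halogenations and on iodide-before-bromide selectivity. On integrity of the lavandulyl centre the two are equal. Against it here: it builds only ring A and leaves ring C and C2/C3 unsolved. A1 has the wrong oxygen free for ring C closure (two protecting-group operations), still needs the C4 carbon, and carries an ethyl ether that only boron halides would cleave, which the alkenes and tertiary alcohol would not survive. A3 needs a two-carbon homologation of 3 and A2 a separate alkylation, so reaching the equivalent of 14 would take clearly more steps than the nine used here.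

Alternative 2: The cut is C4a–C5 and C8–C8a, so ring A is annulated last. Forward, diene A6 would add across C4a=C8a of bromodihydropyranone A5, and loss of HBr and methanol would aromatise to A4. In its favour: C2/C3 are set early on a small molecule, the C4 ketone is present from the start, and ring A arrives with O5 and O7 free. On oxidation-state economy and length of the endgame it is better than the chosen plan (no pivalate exchange, no C–H oxidation); on convergence it is equal. Against it here: the 2π partner is a vinylogous ester, and bis-silyloxy dienes tend to add to pyranones in a conjugate sense and then open the pyranone at O1–C8a, which would destroy ring C. A diene substituted at both its internal and terminal carbons is slow to cyclise, and the Lewis acid usually required threatens the acetals, the alkenes and the β-silyloxy ketone (elimination, epimerisation at C2/C3). Both key steps lack direct precedent; the chosen one has the closer analogy. The overall step count would be similar or slightly lower.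

Alternative 3: The cut is O1–C8a. Forward, the C2 alkoxide of fluoro ketone A8 would displace fluoride ortho to the carbonyl and give A7 with retention at both centres. In its favour: every reaction type is known, so on precedent it is better than the chosen plan. The stereocentres come from acyclic anti-selective chemistry, the ketone is present from the start, and uniform acetal protection makes the endgame equal or shorter. Against it here: a hexasubstituted fluoroarene must be built around the fluorine, with acylation at the most hindered position. The only activating group is a ketone that its two ortho substituents twist out of conjugation, and alkyl groups sit on two of the charge-bearing positions. The displacement would therefore need strong base and heat on a β-hydroxy-α-alkoxy ketone, inviting retro-aldol cleavage and C3 epimerisation, where the chosen plan closes ring C under weak acid. Step count would be comparable.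

Key step: step 14

## Route

Step 1
Reactants: 1 (±)-lavandulol
Product: 2 (S)-lavandulol
Conditions: immobilised Candida antarctica lipase B, vinyl acetate, MTBE, 25 °C, stopped beyond half conversion; chromatographic separation from the acetate
Reagents that add atoms: none
Why: Lipase-catalysed kinetic resolution by enantioselective transesterification with an irreversible acyl donor; the (R)-alcohol is assumed to be acylated faster so that 2 remains, and because selectivity for a β-branched primary alcohol is expected to be modest the conversion is pushed past one half (or the enriched alcohol is resubmitted); the stereocentre itself is never touched.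

Step 2
Reactants: 2 (S)-lavandulol
Product: 3 (S)-lavandulyl iodide [(3S)-3-(iodomethyl)-2,6-dimethylhepta-1,5-diene]
Conditions: I2, PPh3, imidazole, CH2Cl2, 0 °C → rt
Reagents that add atoms: iodine, II
Why: Appel-type iodination of a primary alcohol (SN2 at CH2); the stereocentre is β to the reacting carbon and cannot invert, and the buffered neutral medium leaves both alkenes alone.

Step 3
Reactants: 4 2,4,6-trihydroxybenzaldehyde
Product: 5 2-hydroxy-4,6-bis(methoxymethoxy)benzaldehyde
Conditions: MOMCl (2.1 equiv), i-Pr2NEt, CH2Cl2, 0 °C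
Reagents that add atoms: chloromethyl methyl ether, COCCl
Why: Chelation-controlled partial O-alkylation: the 4-OH and one ortho-OH react, while the other ortho-OH is held by an intramolecular hydrogen bond to the formyl oxygen and stays free; one step thus distinguishes O8a (free) from O5 and O7, and the aldehyde carbon is the future C4.

Step 4
Reactants: 5 2-hydroxy-4,6-bis(methoxymethoxy)benzaldehyde
Product: 6 3-bromo-2-hydroxy-4,6-bis(methoxymethoxy)benzaldehyde
Conditions: NBS (1.0 equiv), i-Pr2NH (10 mol%), CH2Cl2, −40 → 0 °C
Reagents that add atoms: N-bromosuccinimide, O=C1CCC(=O)N1Br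
Why: Electrophilic aromatic bromination with amine-mediated ortho delivery to a phenol; C3 (future C8) is ortho to the free hydroxyl and flanked by only one alkoxy group, so it should react before the more crowded C5, and one equivalent at low temperature limits dibromination.

Step 5
Reactants: 6 3-bromo-2-hydroxy-4,6-bis(methoxymethoxy)benzaldehyde
Product: 7 3-bromo-2-hydroxy-5-iodo-4,6-bis(methoxymethoxy)benzaldehyde
Conditions: NIS (1.1 equiv), MeCN, rt, dark
Reagents that add atoms: N-iodosuccinimide, O=C1CCC(=O)N1I
Why: Electrophilic iodination at the only open ring position (para to the phenol), activated enough to need no acid co-catalyst, which spares the acetals; iodine here and bromine at C3 programme the order of the two cross-couplings.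

Step 6
Reactants: 8 2-methylbut-3-en-2-ol
Product: 9 triethyl[(2-methylbut-3-en-2-yl)oxy]silane
Conditions: TESOTf, 2,6-lutidine, CH2Cl2, 0 °C
Reagents that add atoms: triethylsilyl trifluoromethanesulfonate, CC[Si](CC)(CC)OS(=O)(=O)C(F)(F)F
Why: Silylation of a tertiary alcohol with a silyl triflate and a hindered pyridine base; the ether masks the future side-chain hydroxyl through the organometallic and acid-catalysed steps.

Step 7
Reactants: 9 triethyl[(2-methylbut-3-en-2-yl)oxy]silane; 7 3-bromo-2-hydroxy-5-iodo-4,6-bis(methoxymethoxy)benzaldehyde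
Product: 11 3-bromo-2-hydroxy-4,6-bis(methoxymethoxy)-5-[3-methyl-3-(triethylsilyloxy)butyl]benzaldehyde, via B-alkyl-9-BBN 10 (not isolated)
Conditions: 9, 9-BBN-H dimer, THF, 0 °C → rt; then 7, Pd(dppf)Cl2 (5 mol%), aq. K3PO4, DMF, 25 → 45 °C
Reagents that add atoms: none
Why: Anti-Markovnikov hydroboration of the monosubstituted alkene followed by B-alkyl Suzuki–Miyaura coupling; zerovalent palladium inserts into C–I much faster than into C–Br, so the chain enters at C5 (future C6) and the bromide is kept, while the aqueous base holds the salicylaldehyde as its unreactive phenoxide.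

Step 8
Reactants: 3 (S)-lavandulyl iodide; 11 3-bromo-2-hydroxy-4,6-bis(methoxymethoxy)-5-[3-methyl-3-(triethylsilyloxy)butyl]benzaldehyde
Product: 13 2-hydroxy-4,6-bis(methoxymethoxy)-3-[(2R)-5-methyl-2-(prop-1-en-2-yl)hex-4-en-1-yl]-5-[3-methyl-3-(triethylsilyloxy)butyl]benzaldehyde, via lavandulylzinc iodide 12 (not isolated)
Conditions: 3, Zn dust (activated with 1,2-dibromoethane and TMSCl), LiCl, THF, 40 °C; then slow addition to 11, Pd(OAc)2 (4 mol%), SPhos (8 mol%), THF, 25 → 50 °C
Reagents that add atoms: none
Why: Negishi sp3–sp2 coupling: zinc insertion into the primary iodide gives a reagent whose stereocentre is β to the metal and therefore secure, a bulky biarylphosphine drives reductive elimination at the di-ortho-substituted bromide ahead of β-hydride elimination, and alkylzinc halides tolerate the aldehyde and, when added slowly, the hydrogen-bonded phenol.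

Step 9
Reactants: 13 2-hydroxy-4,6-bis(methoxymethoxy)-3-[(2R)-5-methyl-2-(prop-1-en-2-yl)hex-4-en-1-yl]-5-[3-methyl-3-(triethylsilyloxy)butyl]benzaldehyde
Product: 14 2-(hydroxymethyl)-3,5-bis(methoxymethoxy)-6-[(2R)-5-methyl-2-(prop-1-en-2-yl)hex-4-en-1-yl]-4-[3-methyl-3-(triethylsilyloxy)butyl]phenol
Conditions: NaBH4, THF/EtOH, −10 °C; pH 7 phosphate buffer work-up; used without storage
Reagents that add atoms: none
Why: Borohydride reduction of the aryl aldehyde to the salicyl alcohol; low temperature, short contact and a neutral work-up are needed because this trioxygenated benzylic alcohol ionises easily (premature quinone methide formation or over-reduction to the methyl arene), so 14 is taken straight into step 14.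

Step 10
Reactants: 15 2,4-dihydroxybenzaldehyde
Product: 16 2,4-bis(methoxymethoxy)benzaldehyde
Conditions: MOMCl (3 equiv), K2CO3, acetone, reflux
Reagents that add atoms: chloromethyl methyl ether, COCCl
Why: O-Alkylation of both phenols; the chelated ortho-hydroxyl needs carbonate and heat, which is harmless here because no differentiation is wanted.

Step 11
Reactants: 16 2,4-bis(methoxymethoxy)benzaldehyde
Product: 17 2-{(E)-2-[2,4-bis(methoxymethoxy)phenyl]ethenyl}-4,4,5,5-tetramethyl-1,3,2-dioxaborolane
Conditions: CH2(Bpin)2, lithium 2,2,6,6-tetramethylpiperidide (from the amine and n-BuLi), THF, 0 °C; then 16, −78 °C → rt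
Reagents that add atoms: bis(pinacolato)borylmethane, CC1(C)OB(CB2OC(C)(C)C(C)(C)O2)OC1(C)C
Why: Boron-Wittig olefination: the lithiated geminal bis(boronate) adds to the aldehyde and syn B–O elimination gives the trans alkenylboronate, fixing the (E) geometry that later encodes the trans C2/C3 relationship.

Step 12
Reactants: 17 2-{(E)-2-[2,4-bis(methoxymethoxy)phenyl]ethenyl}-4,4,5,5-tetramethyl-1,3,2-dioxaborolane
Product: 18 potassium {(E)-2-[2,4-bis(methoxymethoxy)phenyl]ethenyl}trifluoroborate
Conditions: KHF2 (aq., 4 equiv), MeOH, 0 °C → rt, short contact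
Reagents that add atoms: potassium hydrogen difluoride, F.[F-].[K+]
Why: Standard conversion of a pinacol boronate into the trifluoroborate, the boron species best suited to copper-mediated C–O coupling; short contact keeps the aryl acetals intact and the alkene geometry is untouched.

Step 13
Reactants: 18 potassium {(E)-2-[2,4-bis(methoxymethoxy)phenyl]ethenyl}trifluoroborate
Product: 19 (E)-2-[2,4-bis(methoxymethoxy)phenyl]ethenyl pivalate
Conditions: t-BuCO2H (3 equiv), CuBr (10 mol%), DMAP (20 mol%), 4 Å MS, O2 (1 atm), MeCN, 40 °C
Reagents that add atoms: pivalic acid, CC(C)(C)C(=O)O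
Why: Copper-catalysed oxidative (Chan–Lam-type) coupling of an alkenyltrifluoroborate with a carboxylic acid, stereoretentive at the alkene, so the (E)-enol ester forms without the E/Z mixture expected from enolate O-acylation of the arylacetaldehyde; pivalate is chosen because it resists acyl transfer to the phenol and benzylic alcohol of 14.

Step 14
Reactants: 14 2-(hydroxymethyl)-3,5-bis(methoxymethoxy)-6-[(2R)-5-methyl-2-(prop-1-en-2-yl)hex-4-en-1-yl]-4-[3-methyl-3-(triethylsilyloxy)butyl]phenol; 19 (E)-2-[2,4-bis(methoxymethoxy)phenyl]ethenyl pivalate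
Product: 21 (2R,3S)-2-[2,4-bis(methoxymethoxy)phenyl]-5,7-bis(methoxymethoxy)-8-[(2R)-5-methyl-2-(prop-1-en-2-yl)hex-4-en-1-yl]-6-[3-methyl-3-(triethylsilyloxy)butyl]chroman-3-yl pivalate, via ortho-quinone methide 20 (not isolated)
Conditions: TRIP [3,3'-bis(2,4,6-triisopropylphenyl)-1,1'-binaphthyl-2,2'-diyl hydrogen phosphate] (10 mol%, enantiomer chosen for the C2/C3 configuration of 21), 19 (1.5 equiv), 5 Å MS, toluene, 0 °C; 14 added by syringe pump
Reagents that add atoms: none
Why: Proposed new method: the phosphoric acid protonates the benzylic hydroxyl of 14, water is lost, and ortho-quinone methide 20 stays hydrogen-bonded (or ion-paired) to the chiral phosphate through O1; 19 then bonds through its acyloxy-bearing carbon to the unsubstituted methide carbon (C3–C4) while positive charge builds at the benzylic carbon, where the 2,4-dialkoxyphenyl ring stabilises it far better than the cross-conjugated pivaloyloxy group could stabilise the alternative, and O1 collapses onto that carbon (O1–C2). The closest known reaction type is the chiral Brønsted acid-catalysed inverse-electron-demand oxa-[4+2] cycloaddition of in situ generated ortho-quinone methides with electron-rich styrenes and enamides to give 2-arylchromans; new here are the enol ester as 2π partner and a methide without an aryl substituent. Ring C closes as a six-membered ring in an asynchronous suprafacial [4+2] event, with C–C bond formation leading and the phenolic oxygen closing onto the benzylic cation. C3 is set in the C3–C4 bond-forming event, the alkene face being chosen by the 3,3'-aryl walls of the phosphate anchored at O1. C2 follows relative to C3 from the (E) geometry of 19; should the process become stepwise, closure with aryl and pivaloyloxy both equatorial, or anti opening of a pivaloxonium intermediate, leads to the same trans isomer. The step needs regioselectivity (ring B donors override the acyloxy group), chemoselectivity for the enol alkene over ring B arene carbons and the much less nucleophilic lavandulyl alkenes, a single quinone methide (only O8a is free because O5 is an ether) and suppression of quinone methide oligomerisation (slow addition of 14, excess 19). The lavandulyl centre is too remote to bias the outcome, so the catalyst alone decides between the (2R,3S) adduct and its (2S,3R) diastereomer.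

Step 15
Reactants: 21 (2R,3S)-flavan-3-yl pivalate as named in step 14
Product: 22 (2R,3S)-2-[2,4-bis(methoxymethoxy)phenyl]-5,7-bis(methoxymethoxy)-8-[(2R)-5-methyl-2-(prop-1-en-2-yl)hex-4-en-1-yl]-6-[3-methyl-3-(triethylsilyloxy)butyl]chroman-3-ol
Conditions: i-Bu2AlH (3 equiv), CH2Cl2, −78 °C; aq. potassium sodium tartrate
Reagents that add atoms: none
Why: Reductive cleavage of the hindered pivalate by an aluminium hydride at low temperature, with no base present; acetals, the silyl ether and the alkenes are inert and no stereocentre is involved.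

Step 16
Reactants: 22 (2R,3S)-flavan-3-ol as named in step 15
Product: 23 tert-butyl{[(2R,3S)-2-[2,4-bis(methoxymethoxy)phenyl]-5,7-bis(methoxymethoxy)-8-[(2R)-5-methyl-2-(prop-1-en-2-yl)hex-4-en-1-yl]-6-[3-methyl-3-(triethylsilyloxy)butyl]chroman-3-yl]oxy}dimethylsilane
Conditions: TBSCl, imidazole, DMAP (cat.), DMF, 40 °C
Reagents that add atoms: tert-butyldimethylsilyl chloride, CC(C)(C)[Si](C)(C)Cl
Why: Silylation of the secondary 3-OH under conditions that do not attack aryl acetals; a non-participating ether is needed because an ester at O3 would capture the C4 cation of step 17 as a dioxolanylium ion and could not later be removed from the α-ketol without base.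

Step 17
Reactants: 23 3-O-silyl flavan as named in step 16
Product: 24 (2R,3S)-3-(tert-butyldimethylsilyloxy)-2-[2,4-bis(methoxymethoxy)phenyl]-5,7-bis(methoxymethoxy)-8-[(2R)-5-methyl-2-(prop-1-en-2-yl)hex-4-en-1-yl]-6-[3-methyl-3-(triethylsilyloxy)butyl]chroman-4-ol (C4 epimers)
Conditions: DDQ (1.5 equiv), CH2Cl2/pH 7 phosphate buffer (10:1), 0 °C → rt
Reagents that add atoms: water, O
Why: DDQ-mediated benzylic oxidation as practised on protected flavan-3-ols: hydride abstraction from C4 gives a cation stabilised by O5, O7 and O1 of ring A, which water traps, expected anti to the C3 silyloxy group; the C4 configuration is irrelevant because step 18 erases it, and isolated alkenes and acetals do not react with DDQ at this temperature.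

Step 18
Reactants: 24 flavan-3,4-diol mono-silyl ether as named in step 17
Product: 25 (2R,3R)-3-(tert-butyldimethylsilyloxy)-2-[2,4-bis(methoxymethoxy)phenyl]-5,7-bis(methoxymethoxy)-8-[(2R)-5-methyl-2-(prop-1-en-2-yl)hex-4-en-1-yl]-6-[3-methyl-3-(triethylsilyloxy)butyl]chroman-4-one
Conditions: Dess–Martin periodinane, NaHCO3, CH2Cl2, 0 °C → rt
Reagents that add atoms: none
Why: Dess–Martin oxidation of the benzylic secondary alcohol to the aryl ketone under buffered, non-basic conditions, so that C3 (now α to the carbonyl) and C2 (β-aryloxy) are not epimerised; the descriptor at C3 changes to (R) by priority only.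

Step 19
Reactants: 25 protected flavanonol as named in step 18
Product: 27 (2R,3R)-3-(tert-butyldimethylsilyloxy)-2-(2,4-dihydroxyphenyl)-5,7-dihydroxy-8-[(2R)-5-methyl-2-(prop-1-en-2-yl)hex-4-en-1-yl]-6-[3-methyl-3-(triethylsilyloxy)butyl]chroman-4-one, via tetrakis(trimethylsilyl) ether 26 (not isolated)
Conditions: TMSOTf, 2,2'-bipyridyl, CH2Cl2, 0 °C → rt; then H2O, rt
Reagents that add atoms: none
Why: Non-protic cleavage of aryl methoxymethyl ethers: the silyl triflate–bipyridyl pair converts each ArOCH2OMe into ArOSiMe3 and an N-(methoxymethyl)pyridinium salt, and water then frees the phenols; no strong free acid is present, which protects the two alkenes and the tertiary C–O bond from phenol-assisted cyclisation.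

Step 20
Reactants: 27 tetraphenol bis-silyl ether as named in step 19
Product: 28 (2R,3R)-2-(2,4-dihydroxyphenyl)-3,5,7-trihydroxy-6-(3-hydroxy-3-methylbutyl)-8-[(2R)-5-methyl-2-(prop-1-en-2-yl)hex-4-en-1-yl]chroman-4-one (CNP0183552.3)
Conditions: HF·pyridine, pyridine, THF, 0 °C → rt; aq. NaHCO3 work-up
Reagents that add atoms: none
Why: Fluoride-mediated cleavage of the secondary TBS and tertiary TES ethers in a buffered, weakly acidic medium, which avoids both base-induced ring opening or epimerisation of the flavanonol and acid-induced cyclisations; no stereocentre is involved.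

## Compound list

1 | (±)-lavandulol [rac-5-methyl-2-(prop-1-en-2-yl)hex-4-en-1-ol] | C=C(C)C(CC=C(C)C)CO | starting material
2 | (S)-lavandulol | C=C(C)[C@H](CC=C(C)C)CO | intermediate
3 | (S)-lavandulyl iodide [(3S)-3-(iodomethyl)-2,6-dimethylhepta-1,5-diene] | C=C(C)[C@H](CC=C(C)C)CI | intermediate
4 | 2,4,6-trihydroxybenzaldehyde | O=Cc1c(O)cc(O)cc1O | starting material
5 | 2-hydroxy-4,6-bis(methoxymethoxy)benzaldehyde | O=Cc1c(O)cc(OCOC)cc1OCOC | intermediate
6 | 3-bromo-2-hydroxy-4,6-bis(methoxymethoxy)benzaldehyde | O=Cc1c(O)c(Br)c(OCOC)cc1OCOC | intermediate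
7 | 3-bromo-2-hydroxy-5-iodo-4,6-bis(methoxymethoxy)benzaldehyde | O=Cc1c(O)c(Br)c(OCOC)c(I)c1OCOC | intermediate
8 | 2-methylbut-3-en-2-ol | C=CC(C)(C)O | starting material
9 | triethyl[(2-methylbut-3-en-2-yl)oxy]silane | C=CC(C)(C)O[Si](CC)(CC)CC | intermediate
10 | 9-[3-methyl-3-(triethylsilyloxy)butyl]-9-borabicyclo[3.3.1]nonane | CC[Si](CC)(CC)OC(C)(C)CCB1C2CCCC1CCC2 | intermediate (not isolated)
11 | 3-bromo-2-hydroxy-4,6-bis(methoxymethoxy)-5-[3-methyl-3-(triethylsilyloxy)butyl]benzaldehyde | O=Cc1c(O)c(Br)c(OCOC)c(CCC(C)(C)O[Si](CC)(CC)CC)c1OCOC | intermediate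
12 | [(2S)-5-methyl-2-(prop-1-en-2-yl)hex-4-en-1-yl]zinc iodide | C=C(C)[C@H](CC=C(C)C)C[Zn]I | intermediate (not isolated)
13 | 2-hydroxy-4,6-bis(methoxymethoxy)-3-[(2R)-5-methyl-2-(prop-1-en-2-yl)hex-4-en-1-yl]-5-[3-methyl-3-(triethylsilyloxy)butyl]benzaldehyde | C=C(C)[C@H](CC=C(C)C)Cc1c(O)c(C=O)c(OCOC)c(CCC(C)(C)O[Si](CC)(CC)CC)c1OCOC | intermediate
14 | 2-(hydroxymethyl)-3,5-bis(methoxymethoxy)-6-[(2R)-5-methyl-2-(prop-1-en-2-yl)hex-4-en-1-yl]-4-[3-methyl-3-(triethylsilyloxy)butyl]phenol (ring A salicyl alcohol) | C=C(C)[C@H](CC=C(C)C)Cc1c(OCOC)c(CCC(C)(C)O[Si](CC)(CC)CC)c(OCOC)c(CO)c1O | intermediate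
15 | 2,4-dihydroxybenzaldehyde | O=Cc1ccc(O)cc1O | starting material
16 | 2,4-bis(methoxymethoxy)benzaldehyde | COCOc1ccc(C=O)c(OCOC)c1 | intermediate
17 | 2-{(E)-2-[2,4-bis(methoxymethoxy)phenyl]ethenyl}-4,4,5,5-tetramethyl-1,3,2-dioxaborolane | COCOc1ccc(/C=C/B2OC(C)(C)C(C)(C)O2)c(OCOC)c1 | intermediate
18 | potassium {(E)-2-[2,4-bis(methoxymethoxy)phenyl]ethenyl}trifluoroborate | COCOc1ccc(/C=C/[B-](F)(F)F)c(OCOC)c1.[K+] | intermediate
19 | (E)-2-[2,4-bis(methoxymethoxy)phenyl]ethenyl pivalate | COCOc1ccc(/C=C/OC(=O)C(C)(C)C)c(OCOC)c1 | intermediate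
20 | 3,5-bis(methoxymethoxy)-6-methylidene-2-[(2R)-5-methyl-2-(prop-1-en-2-yl)hex-4-en-1-yl]-4-[3-methyl-3-(triethylsilyloxy)butyl]cyclohexa-2,4-dien-1-one (ortho-quinone methide) | C=C(C)[C@H](CC=C(C)C)CC1=C(OCOC)C(CCC(C)(C)O[Si](CC)(CC)CC)=C(OCOC)C(=C)C1=O | intermediate (not isolated)
21 | (2R,3S)-2-[2,4-bis(methoxymethoxy)phenyl]-5,7-bis(methoxymethoxy)-8-[(2R)-lavandulyl]-6-[3-methyl-3-(triethylsilyloxy)butyl]chroman-3-yl pivalate | C=C(C)[C@H](CC=C(C)C)Cc1c(OCOC)c(CCC(C)(C)O[Si](CC)(CC)CC)c(OCOC)c2c1O[C@H](c1ccc(OCOC)cc1OCOC)[C@@H](OC(=O)C(C)(C)C)C2 | intermediate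
22 | (2R,3S)-flavan-3-ol corresponding to 21 | C=C(C)[C@H](CC=C(C)C)Cc1c(OCOC)c(CCC(C)(C)O[Si](CC)(CC)CC)c(OCOC)c2c1O[C@H](c1ccc(OCOC)cc1OCOC)[C@@H](O)C2 | intermediate
23 | (2R,3S)-3-O-tert-butyldimethylsilyl ether of 22 | C=C(C)[C@H](CC=C(C)C)Cc1c(OCOC)c(CCC(C)(C)O[Si](CC)(CC)CC)c(OCOC)c2c1O[C@H](c1ccc(OCOC)cc1OCOC)[C@@H](O[Si](C)(C)C(C)(C)C)C2 | intermediate
24 | (2R,3S)-3-(tert-butyldimethylsilyloxy)flavan-4-ol corresponding to 23 (C4 epimers) | C=C(C)[C@H](CC=C(C)C)Cc1c(OCOC)c(CCC(C)(C)O[Si](CC)(CC)CC)c(OCOC)c2c1O[C@H](c1ccc(OCOC)cc1OCOC)[C@@H](O[Si](C)(C)C(C)(C)C)C2O | intermediate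
25 | (2R,3R)-3-(tert-butyldimethylsilyloxy)-2-[2,4-bis(methoxymethoxy)phenyl]-5,7-bis(methoxymethoxy)-8-[(2R)-lavandulyl]-6-[3-methyl-3-(triethylsilyloxy)butyl]chroman-4-one | C=C(C)[C@H](CC=C(C)C)Cc1c(OCOC)c(CCC(C)(C)O[Si](CC)(CC)CC)c(OCOC)c2c1O[C@H](c1ccc(OCOC)cc1OCOC)[C@@H](O[Si](C)(C)C(C)(C)C)C2=O | intermediate
26 | tetrakis(trimethylsilyl) aryl ether of 27 (O5, O7, O2', O4') | C=C(C)[C@H](CC=C(C)C)Cc1c(O[Si](C)(C)C)c(CCC(C)(C)O[Si](CC)(CC)CC)c(O[Si](C)(C)C)c2c1O[C@H](c1ccc(O[Si](C)(C)C)cc1O[Si](C)(C)C)[C@@H](O[Si](C)(C)C(C)(C)C)C2=O | intermediate (not isolated)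
27 | (2R,3R)-3-(tert-butyldimethylsilyloxy)-2-(2,4-dihydroxyphenyl)-5,7-dihydroxy-8-[(2R)-lavandulyl]-6-[3-methyl-3-(triethylsilyloxy)butyl]chroman-4-one | C=C(C)[C@H](CC=C(C)C)Cc1c(O)c(CCC(C)(C)O[Si](CC)(CC)CC)c(O)c2c1O[C@H](c1ccc(O)cc1O)[C@@H](O[Si](C)(C)C(C)(C)C)C2=O | intermediate
28 | (2R,3R)-2-(2,4-dihydroxyphenyl)-3,5,7-trihydroxy-6-(3-hydroxy-3-methylbutyl)-8-[(2R)-5-methyl-2-(prop-1-en-2-yl)hex-4-en-1-yl]chroman-4-one | C=C(C)[C@H](CC=C(C)C)Cc1c(O)c(CCC(C)(C)O)c(O)c2c1O[C@H](c1ccc(O)cc1O)[C@@H](O)C2=O | target

## Step count and least certain steps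

Total step count: 20. Longest linear sequence: 13 steps (4 → 5 → 6 → 7 → 11 → 13 → 14 → 21 → 22 → 23 → 24 → 25 → 27 → 28).

Step 14 (key step, new method). Most likely failure: poor facial selectivity, because the enol ester has no hydrogen-bond donor to dock on the phosphate and the lavandulyl centre gives no help, so the two trans diastereomers would form together and be hard to separate. Oligomerisation of the quinone methide and Friedel–Crafts attack by ring B are secondary risks. Fallback with known chemistry, setting out from 13 and 16 and returning at 25: 13 is treated with MeMgBr to give carbinol F1, which is oxidised (Dess–Martin periodinane) to the 2-hydroxyacetophenone F2. Claisen–Schmidt condensation of F2 with 16 (KOH, EtOH) gives the (E)-2'-hydroxychalcone F3, and the phenol is allylated (allyl bromide, K2CO3) to F4. Juliá–Colonna epoxidation (poly-L-leucine, urea–H2O2, DBU, THF) attacks only the electron-poor enone double bond and should give the trans (αR,βS)-epoxide F5. Pd(PPh3)4 with morpholine frees phenol F6, which under mild acid (PPTS) closes in the 6-endo mode at the benzylic carbon with inversion to the trans-3-hydroxyflavanone F7. Silylation (TBSCl, imidazole) gives 25, and steps 15–18 are then not needed.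

Step 7. Most likely failure: slow coupling at a carbon flanked by two alkoxy groups, leading to hydrodeiodination or loss of discrimination between iodide and bromide. Fallback, from 7 back to 11: the TES ether F8 of 2-methylbut-3-yn-2-ol is joined to 7 by Sonogashira coupling (Pd(PPh3)2Cl2, CuI, Et3N), which is selective for iodide and little affected by crowding, to give aryl alkyne F9. Homogeneous hydrogenation (H2, RhCl(PPh3)3), which leaves the aryl bromide alone, then gives 11.

Step 8. Most likely failure: β-hydride elimination from the alkylpalladium intermediate (the β-hydrogen is allylic and tertiary), or protonolysis of the zinc reagent by the phenol, wasting the chiral fragment. Fallback, from 3 and 11 back to 13: iodine–lithium exchange on 3 (t-BuLi, −78 °C) gives (S)-lavandulyllithium F10, which is captured with B-methoxy-9-BBN as borate F11. B-alkyl Suzuki–Miyaura coupling of F11 with 11 (Pd(dppf)Cl2, K3PO4, DMF) gives 13; the borate is not protonated by the phenoxide and transmetalates under the conditions that tolerate the aldehyde in step 7.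

Step 17. Most likely failure: competing hydride abstraction at C2, which is benzylic to the dialkoxyphenyl ring and α to O1, or over-oxidation. Fallback, from 23 back to 24: benzylic acetoxylation with Pb(OAc)4 in benzene, a ligand-transfer oxidation known for C4 of flavan-3-ol ethers, gives 4-acetate F12; methanolysis (K2CO3, MeOH) gives 24. The detour described for step 14 also avoids this oxidation altogether.

Step 19. Most likely failure: incomplete cleavage of four acetals, or C-alkylation of the freed resorcinol ring by the formaldehyde equivalent released during hydrolysis. Fallback, from 25 to 28: the order is reversed. HF·pyridine first removes both silyl groups to give tetra-acetal F13, and the acetals are then cleaved by thiolysis (ZnBr2, n-PrSH, CH2Cl2, 0 °C), in which the thiol captures the methoxymethyl unit irreversibly, giving 28.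

## Further compounds

F1 | step 14 | 1-{2-hydroxy-4,6-bis(methoxymethoxy)-3-[(2R)-5-methyl-2-(prop-1-en-2-yl)hex-4-en-1-yl]-5-[3-methyl-3-(triethylsilyloxy)butyl]phenyl}ethan-1-ol (carbinol epimers) | C=C(C)[C@H](CC=C(C)C)Cc1c(O)c(C(C)O)c(OCOC)c(CCC(C)(C)O[Si](CC)(CC)CC)c1OCOC
F2 | step 14 | 1-{2-hydroxy-4,6-bis(methoxymethoxy)-3-[(2R)-5-methyl-2-(prop-1-en-2-yl)hex-4-en-1-yl]-5-[3-methyl-3-(triethylsilyloxy)butyl]phenyl}ethan-1-one | C=C(C)[C@H](CC=C(C)C)Cc1c(O)c(C(C)=O)c(OCOC)c(CCC(C)(C)O[Si](CC)(CC)CC)c1OCOC
F3 | step 14 | (E)-3-[2,4-bis(methoxymethoxy)phenyl]-1-{2-hydroxy-4,6-bis(methoxymethoxy)-3-[(2R)-lavandulyl]-5-[3-methyl-3-(triethylsilyloxy)butyl]phenyl}prop-2-en-1-one | C=C(C)[C@H](CC=C(C)C)Cc1c(O)c(C(=O)/C=C/c2ccc(OCOC)cc2OCOC)c(OCOC)c(CCC(C)(C)O[Si](CC)(CC)CC)c1OCOC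
F4 | step 14 | 2'-O-allyl ether of F3 | C=C(C)[C@H](CC=C(C)C)Cc1c(OCC=C)c(C(=O)/C=C/c2ccc(OCOC)cc2OCOC)c(OCOC)c(CCC(C)(C)O[Si](CC)(CC)CC)c1OCOC
F5 | step 14 | {(2R,3S)-3-[2,4-bis(methoxymethoxy)phenyl]oxiran-2-yl} ketone derived from F4 (trans-epoxide) | C=C(C)[C@H](CC=C(C)C)Cc1c(OCC=C)c(C(=O)[C@@H]2O[C@H]2c2ccc(OCOC)cc2OCOC)c(OCOC)c(CCC(C)(C)O[Si](CC)(CC)CC)c1OCOC
F6 | step 14 | 2'-hydroxy (2R,3S)-epoxy ketone from deallylation of F5 | C=C(C)[C@H](CC=C(C)C)Cc1c(O)c(C(=O)[C@@H]2O[C@H]2c2ccc(OCOC)cc2OCOC)c(OCOC)c(CCC(C)(C)O[Si](CC)(CC)CC)c1OCOC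
F7 | step 14 | (2R,3R)-2-[2,4-bis(methoxymethoxy)phenyl]-3-hydroxy-5,7-bis(methoxymethoxy)-8-[(2R)-lavandulyl]-6-[3-methyl-3-(triethylsilyloxy)butyl]chroman-4-one | C=C(C)[C@H](CC=C(C)C)Cc1c(OCOC)c(CCC(C)(C)O[Si](CC)(CC)CC)c(OCOC)c2c1O[C@H](c1ccc(OCOC)cc1OCOC)[C@@H](O)C2=O
F8 | step 7 | triethyl[(2-methylbut-3-yn-2-yl)oxy]silane | C#CC(C)(C)O[Si](CC)(CC)CC
F9 | step 7 | 3-bromo-2-hydroxy-4,6-bis(methoxymethoxy)-5-[3-methyl-3-(triethylsilyloxy)but-1-yn-1-yl]benzaldehyde | O=Cc1c(O)c(Br)c(OCOC)c(C#CC(C)(C)O[Si](CC)(CC)CC)c1OCOC
F10 | step 8 | [(2S)-5-methyl-2-(prop-1-en-2-yl)hex-4-en-1-yl]lithium | C=C(C)[C@H](CC=C(C)C)C[Li]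
F11 | step 8 | lithium 9-methoxy-9-[(2S)-5-methyl-2-(prop-1-en-2-yl)hex-4-en-1-yl]-9-boranuidabicyclo[3.3.1]nonane | [Li+].C=C(C)[C@H](CC=C(C)C)C[B-]1(OC)C2CCCC1CCC2
F12 | step 17 | 4-acetate of 24 (C4 epimers) | C=C(C)[C@H](CC=C(C)C)Cc1c(OCOC)c(CCC(C)(C)O[Si](CC)(CC)CC)c(OCOC)c2c1O[C@H](c1ccc(OCOC)cc1OCOC)[C@@H](O[Si](C)(C)C(C)(C)C)C2OC(C)=O
F13 | step 19 | (2R,3R)-2-[2,4-bis(methoxymethoxy)phenyl]-3-hydroxy-6-(3-hydroxy-3-methylbutyl)-5,7-bis(methoxymethoxy)-8-[(2R)-lavandulyl]chroman-4-one | C=C(C)[C@H](CC=C(C)C)Cc1c(OCOC)c(CCC(C)(C)O)c(OCOC)c2c1O[C@H](c1ccc(OCOC)cc1OCOC)[C@@H](O)C2=O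
A1 | alternative 1 | 3-ethoxy-6-[(2R)-5-methyl-2-(prop-1-en-2-yl)hex-4-en-1-yl]-2-[3-methyl-3-(triethylsilyloxy)butyl]-5-(triisopropylsilyloxy)phenol | C=C(C)[C@H](CC=C(C)C)Cc1c(O)c(CCC(C)(C)O[Si](CC)(CC)CC)c(OCC)cc1O[Si](C(C)C)(C(C)C)C(C)C
A2 | alternative 1 | 3-ethoxy-4-[3-methyl-3-(triethylsilyloxy)butyl]cyclobut-2-en-1-one | CCOC1=CC(=O)C1CCC(C)(C)O[Si](CC)(CC)CC
A3 | alternative 1 | triisopropyl{[(4R)-7-methyl-4-(prop-1-en-2-yl)oct-6-en-1-yn-1-yl]oxy}silane | C=C(C)[C@H](CC=C(C)C)CC#CO[Si](C(C)C)(C(C)C)C(C)C
A4 | alternative 2 | (2R,3R)-2-[2,4-bis(methoxymethoxy)phenyl]-3-(tert-butyldimethylsilyloxy)-5,7-dihydroxy-8-[(2R)-lavandulyl]-6-[3-methyl-3-(triethylsilyloxy)butyl]chroman-4-one | C=C(C)[C@H](CC=C(C)C)Cc1c(O)c(CCC(C)(C)O[Si](CC)(CC)CC)c(O)c2c1O[C@H](c1ccc(OCOC)cc1OCOC)[C@@H](O[Si](C)(C)C(C)(C)C)C2=O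
A5 | alternative 2 | (2R,3R)-2-[2,4-bis(methoxymethoxy)phenyl]-5-bromo-3-(tert-butyldimethylsilyloxy)-2,3-dihydro-4H-pyran-4-one | BrC1=CO[C@H](c2ccc(OCOC)cc2OCOC)[C@@H](O[Si](C)(C)C(C)(C)C)C1=O
A6 | alternative 2 | 1-methoxy-1,3-bis(trimethylsilyloxy)buta-1,3-diene bearing the 3-methyl-3-(triethylsilyloxy)butyl chain on C2 and the (R)-lavandulyl group on C4 | COC(O[Si](C)(C)C)=C(CCC(C)(C)O[Si](CC)(CC)CC)C(O[Si](C)(C)C)=CC[C@H](C(C)=C)CC=C(C)C
A7 | alternative 3 | (2R,3R)-2-[2,4-bis(methoxymethoxy)phenyl]-3,5,7-tris(methoxymethoxy)-8-[(2R)-lavandulyl]-6-[3-methyl-3-(triethylsilyloxy)butyl]chroman-4-one | C=C(C)[C@H](CC=C(C)C)Cc1c(OCOC)c(CCC(C)(C)O[Si](CC)(CC)CC)c(OCOC)c2c1O[C@H](c1ccc(OCOC)cc1OCOC)[C@@H](OCOC)C2=O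
A8 | alternative 3 | (2R,3R)-3-[2,4-bis(methoxymethoxy)phenyl]-1-{2-fluoro-4,6-bis(methoxymethoxy)-3-[(2R)-lavandulyl]-5-[3-methyl-3-(triethylsilyloxy)butyl]phenyl}-3-hydroxy-2-(methoxymethoxy)propan-1-one | C=C(C)[C@H](CC=C(C)C)Cc1c(OCOC)c(CCC(C)(C)O[Si](CC)(CC)CC)c(OCOC)c(C(=O)[C@H](OCOC)[C@H](O)c2ccc(OCOC)cc2OCOC)c1F
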